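**The constants.** The constants set two rates against each other: the partner step makes target, and two first-order steps lose it. Heating from 40 °C to 70 °C speeds the partner step by 12. The loss to over-reaction product B shares the activation energy of the substrate step, so it speeds by 32, which is faster.

| flask | substrate | partner | temperature | time | remark |
|---|---|---|---|---|---|
| oak | 1.1 M | 1.32 M | 70 °C | 20 h |  |
| cedar | 1.1 M | 1.32 M | 40 °C | 20 h |  |
| maple | 1.1 M | 1.32 M |  | 20 h | at 40 °C until 4.0 h, from then on at 70 °C |

    substrate → intermediate (k1 = 0.152 h⁻¹, Ea1 = 103 kJ mol⁻¹)
    partner + intermediate → target (k2 = 0.143 M⁻¹ h⁻¹, Ea2 = 73.0 kJ mol⁻¹)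
    target → over-reaction product A (k3 = 1.68 × 10⁻⁴ h⁻¹, Ea3 = 109 kJ mol⁻¹)
    target → over-reaction product B (k4 = 0.00601 h⁻¹, Ea4 = 103 kJ mol⁻¹)
    (constants at 40 °C)

- all constants are for 40 °C and move with temperature by the activation energies

- the flask that comes out highest in amount of target, in percent of the substrate charged, or "all alike" when all lie within 1.5 percentage points (oak / cedar / maple / all alike)
- target at the end, in percent of the substrate charged, oak
- target at the end, in percent of the substrate charged, cedar
- target at the end, in percent of the substrate charged, maple

**The count.** We add the two loss constants. That gives 0.00618 h⁻¹ at 40 °C, and 0.197 h⁻¹ at 70 °C, where the loss to over-reaction product A speeds by 39. Over cedar's 20 h this makes 0.124 turnovers. This number, the loss constant times the hours at that temperature, summed over the run, is the loss count. Oak's count is 3.95. Maple's is 3.18, since 4.0 h of its run are cool.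

**Reading it.** Target present from the start survives as exp(−count). That gives 88.4 % for cedar, 4.14 % for maple and 1.93 % for oak. Cedar has the smallest count, so we expect cedar highest.

**One number?** The count says nothing about making target. In cedar the substrate step gets 3.04 turnovers. The partner step, pseudo-first-order with constant k2·c(partner), gets 3.78 at the charged c(partner), and c(partner) falls. With so few turnovers in a chain of two steps, we expect part of the charge still on its way, and cedar below its survival. In oak and maple, target made late sees fewer loss turnovers, so we expect them somewhat above their survivals. The one number gives us the order of the flasks, not their yields.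

**The forecast.** The forecast names cedar, with oak 2.7 %, cedar 67 % and maple 5.6 %. Its grounds for cedar: “its loss is slow, so cedar keeps most of what forms”.

**The result.** The simulation gives cedar: oak 2.64 %, cedar 67.0 %, maple 5.57 %. In cedar at 20.0 h, target is still made 4.32 times faster than it is used up, and its half-life by the passing into over-reaction product B, 120 h, is long against the 20 h of the run. Cedar left to 200 h has a loss count of 1.24 and a survival of 29.1 %, and its target stands at 32.7 % of the substrate charged.

(The rate constants are made up; the result is computed.)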